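**Strategy.** Eudesmane numbering is used (ring A: C1–C5 and C10; ring B: C5–C10; side chain C11). The plan rests on cutting C5–C10 and C7–C8, which opens both rings to one acyclic trienal. In a single Lewis-acid cascade the C4=C5 alkene adds to the Z-enal carbon C10 (closing ring A), the C3 tert-butyl carbonate captures the C4 cation as the cis-3,4-carbonate, and the liberated aldehyde C8 closes ring B by a carbonyl-ene reaction with the prenyl alkene at C7. The step exploits the 1,3-spacing of C8 and C10, the cis-3,4-diol on quaternary C4 and the trans ring fusion. The precursor is (2Z,6R,7E)-6-Boc-oxy-3,7,11-trimethyldodeca-2,7,10-trienal.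

Key step: step 7

Remark on the chemistry: the open-chain precursors are named as dodecatrienes; their C1, C3, C6, C7, C8 and C10 become C8, C10, C3, C4, C5 and C7 of the eudesmane.

Step 1
Reactants: 1 neryl acetate
Product: 2 (2Z)-3-methyl-6-oxohex-2-en-1-yl acetate
Conditions: O3 (1.0 equiv), CH2Cl2, −78 °C; then Me2S, −78 °C → rt
Reagents that add atoms: ozone, O=[O+][O-]
Why: Chemoselective ozonolysis; the electron-rich terminal isopropylidene alkene should react before the alkene deactivated by the allylic acetate, and reductive work-up leaves the Z geometry untouched.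

Step 2
Reactants: 3 prenyl bromide; 4 prop-1-yn-1-ylmagnesium bromide
Product: 5 6-methylhept-5-en-2-yne
Conditions: CuBr·SMe2 (5 mol %), THF, 0 °C → rt
Reagents that add atoms: none
Why: Copper-catalysed SN2 coupling of an alkynyl Grignard reagent with a primary allylic bromide should give the skipped enyne at the unhindered terminus.

Step 3
Reactants: 5 6-methylhept-5-en-2-yne; 2 (2Z)-3-methyl-6-oxohex-2-en-1-yl acetate
Product: 8 (2Z,6R,7E)-6-hydroxy-3,7,11-trimethyldodeca-2,7,10-trien-1-yl acetate, via alkenylzirconocene chloride 6 (not isolated), via alkenyl(methyl)zinc 7 (not isolated)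
Conditions: Cp2Zr(H)Cl, CH2Cl2, rt; Me2Zn, toluene, −65 °C; (2S)-(−)-3-exo-morpholinoisoborneol (10 mol %, the enantiomer that delivers to the Si face of 2), then 2, −30 → 0 °C; aq. NH4Cl
Reagents that add atoms: none
Why: Syn hydrozirconation with zirconium at the methyl-bearing alkyne carbon fixes the E trisubstituted alkene, and after transmetalation the amino-alcohol ligand should deliver the alkenyl group to the Si face of the aldehyde (catalytic asymmetric alkenylzinc addition), setting the carbinol centre as R; the acetate tolerates the zinc reagent.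

Step 4
Reactants: 8 (2Z,6R,7E)-6-hydroxy-3,7,11-trimethyldodeca-2,7,10-trien-1-yl acetate
Product: 9 (2Z,6R,7E)-6-[(tert-butoxycarbonyl)oxy]-3,7,11-trimethyldodeca-2,7,10-trien-1-yl acetate
Conditions: Boc2O, DMAP, Et3N, CH2Cl2, 0 °C → rt
Reagents that add atoms: di-tert-butyl dicarbonate, CC(C)(C)OC(=O)OC(=O)OC(C)(C)C
Why: DMAP-catalysed acylation of the secondary allylic alcohol should give the tert-butyl carbonate without touching the stereocentre.

Step 5
Reactants: 9 (2Z,6R,7E)-6-[(tert-butoxycarbonyl)oxy]-3,7,11-trimethyldodeca-2,7,10-trien-1-yl acetate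
Product: 10 tert-butyl (2Z,6R,7E)-1-hydroxy-3,7,11-trimethyldodeca-2,7,10-trien-6-yl carbonate
Conditions: K2CO3 (cat.), MeOH, 0 °C
Reagents that add atoms: none
Why: Transesterification; the unhindered primary acetate should be methanolysed far faster than the hindered secondary tert-butyl carbonate.

Step 6
Reactants: 10 tert-butyl (2Z,6R,7E)-1-hydroxy-3,7,11-trimethyldodeca-2,7,10-trien-6-yl carbonate
Product: 11 tert-butyl (2Z,6R,7E)-3,7,11-trimethyl-1-oxododeca-2,7,10-trien-6-yl carbonate
Conditions: MnO2 (activated, excess), CH2Cl2, rt, dark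
Reagents that add atoms: none
Why: Allylic oxidation with MnO2 is neutral and should give the enal with the Z geometry retained, as in nerol to neral.

Step 7
Reactants: 11 tert-butyl (2Z,6R,7E)-3,7,11-trimethyl-1-oxododeca-2,7,10-trien-6-yl carbonate
Product: 12 (3R,4S,5R,7R,8S,10R)-8-hydroxyeudesm-11-ene-3,4-diyl carbonate (trans-fused; 3α,4α-carbonate; 7β-isopropenyl; 8α-hydroxy)
Conditions: BF3·OEt2 (2 equiv), CH2Cl2 (0.01 M), −78 → −20 °C; aq. NaHCO3
Reagents that add atoms: none
Why: BF3 activates the enal, the C4=C5 alkene adds through C5 to the β-carbon C10 (Lewis-acid-induced conjugate addition of an alkene to an enal, a cation–olefin cyclization), the axial C3 tert-butyl carbonate captures the C4 cation as the cyclic carbonate with loss of isobutene (carbonate termination as in halo- and proto-carbonation), and the proton so released converts the boron enolate into the aldehyde C8, which closes onto the prenyl alkene by an intramolecular carbonyl-ene reaction of the citronellal-to-isopulegol kind. These three events are each known reaction types; running them in one flask is the risk accepted here. Ring A closes 6-endo-trig through a chair, the carbonate ring 5-exo, ring B through a six-membered chair ene transition state. C10 is controlled by the Z-enal (allylic 1,3-strain between C8 and C2 turns C9 equatorial and the methyl axial), C5 by the E alkene in the chair (C6 equatorial, hence trans fusion), C4 by anti addition across C4=C5 (oxygen equatorial, methyl axial), and the absolute sense of all three by C3, whose carbonate reaches C4 only from an axial position opposite the new C5–C10 bond; C7 and C8 form equatorial and are erased later. The step needs the carbonate-bearing alkene, not the more electron-rich prenyl alkene, to attack C10, which ring size secures (six- against eight-membered), and it needs the allylic carbonate not to ionize, which low temperature and the stronger basicity of the aldehyde oxygen should secure.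

Step 8
Reactants: 12 (3R,4S,5R,7R,8S,10R)-8-hydroxyeudesm-11-ene-3,4-diyl carbonate
Product: 13 (3R,4S,5R,7R,10R)-8-oxoeudesm-11-ene-3,4-diyl carbonate
Conditions: Dess–Martin periodinane, NaHCO3, CH2Cl2, 0 °C → rt
Reagents that add atoms: none
Why: Buffered Dess–Martin oxidation of the secondary alcohol should give the ketone without moving the isopropenyl double bond.

Step 9
Reactants: 13 (3R,4S,5R,7R,10R)-8-oxoeudesm-11-ene-3,4-diyl carbonate
Product: 15 (3R,4S,5R,7S,10R)-7,11-epoxy-3,4-dihydroxyeudesman-8-one, via enone diol 14 (not isolated)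
Conditions: K2CO3, MeOH, rt; then 30 % aq. H2O2, aq. NaOH, 0 °C → rt
Reagents that add atoms: hydrogen peroxide, OO
Why: Base should cleave the cyclic carbonate by transesterification and conjugate the alkene into the tetrasubstituted enone; Weitz–Scheffer epoxidation then adds hydroperoxide at C11, and the enolate should close on oxygen from the axial α-face of C7 through a chair, keeping the bulky CMe2 group equatorial, which sets C7.

Step 10
Reactants: 15 (3R,4S,5R,7S,10R)-7,11-epoxy-3,4-dihydroxyeudesman-8-one
Product: 16 (3R,4S,5R,7S,10R)-3,4,7,11-tetrahydroxyeudesman-8-one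
Conditions: HClO4 (dilute aq.), THF, 0 °C → rt
Reagents that add atoms: water, O
Why: Acid-catalysed epoxide hydrolysis; water should attack the tertiary carbon C11 remote from the carbonyl, so the C7–O bond and its configuration are kept.

Step 11
Reactants: 17 methyl angelate
Product: 18 angelyl alcohol, (2Z)-2-methylbut-2-en-1-ol
Conditions: DIBAL-H, Et2O, −78 → 0 °C; aq. Rochelle salt
Reagents that add atoms: none
Why: Hydride reduction of the ester at low temperature should give the allylic alcohol without Z-to-E isomerization.

Step 12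
Reactants: 18 angelyl alcohol
Product: 19 [(2R,3S)-2,3-dimethyloxiran-2-yl]methanol
Conditions: Ti(OiPr)4 (10 mol %), D-(−)-diethyl tartrate (12 mol %), t-BuOOH, 4 Å molecular sieves, CH2Cl2, −20 °C; non-aqueous work-up
Reagents that add atoms: tert-butyl hydroperoxide, CC(C)(C)OO
Why: Sharpless asymmetric epoxidation; D-(−)-tartrate should deliver oxygen to the face that gives the (2R,3S)-epoxy alcohol, and the Z alkene translates into the trans disposition of the two methyl groups.

Step 13
Reactants: 19 [(2R,3S)-2,3-dimethyloxiran-2-yl]methanol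
Product: 20 (2S,3S)-2,3-dimethyloxirane-2-carboxylic acid
Conditions: TEMPO (cat.), PhI(OAc)2, MeCN/H2O, rt
Reagents that add atoms: water, O
Why: Oxoammonium oxidation should take the primary alcohol through the aldehyde hydrate to the acid without opening the epoxide; the stereocentres are untouched (the C2 descriptor changes by priority only).

Step 14
Reactants: 20 (2S,3S)-2,3-dimethyloxirane-2-carboxylic acid; 16 (3R,4S,5R,7S,10R)-3,4,7,11-tetrahydroxyeudesman-8-one
Product: 22 (3R,4S,5R,7S,10R)-4,7,11-trihydroxy-8-oxoeudesman-3-yl (2S,3S)-2,3-dimethyloxirane-2-carboxylate, via mixed anhydride 21 (not isolated)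
Conditions: 2,4,6-trichlorobenzoyl chloride, Et3N, THF, rt; then 16, DMAP, toluene, rt
Reagents that add atoms: none
Why: Yamaguchi esterification; the mixed anhydride should acylate only the secondary C3 hydroxyl, the three tertiary hydroxyls being too hindered, and no stereocentre is affected.

**Compound list**

1 | neryl acetate, (2Z)-3,7-dimethylocta-2,6-dien-1-yl acetate | CC(C)=CCC/C(C)=C\COC(C)=O | starting material
2 | (2Z)-3-methyl-6-oxohex-2-en-1-yl acetate | O=CCC/C(C)=C\COC(C)=O | intermediate
3 | prenyl bromide, 1-bromo-3-methylbut-2-ene | CC(C)=CCBr | starting material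
4 | prop-1-yn-1-ylmagnesium bromide | CC#C[Mg]Br | starting material
5 | 6-methylhept-5-en-2-yne | CC#CCC=C(C)C | intermediate
6 | chloro[(2E)-6-methylhepta-2,5-dien-2-yl]zirconocene | C/C(=C\CC=C(C)C)[Zr](Cl)(C1C=CC=C1)C1C=CC=C1 | intermediate
7 | methyl[(2E)-6-methylhepta-2,5-dien-2-yl]zinc | C/C(=C\CC=C(C)C)[Zn]C | intermediate
8 | (2Z,6R,7E)-6-hydroxy-3,7,11-trimethyldodeca-2,7,10-trien-1-yl acetate | CC(=O)OC/C=C(C)\CC[C@@H](O)/C(C)=C/CC=C(C)C | intermediate
9 | (2Z,6R,7E)-6-[(tert-butoxycarbonyl)oxy]-3,7,11-trimethyldodeca-2,7,10-trien-1-yl acetate | CC(=O)OC/C=C(C)\CC[C@@H](OC(=O)OC(C)(C)C)/C(C)=C/CC=C(C)C | intermediate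
10 | tert-butyl (2Z,6R,7E)-1-hydroxy-3,7,11-trimethyldodeca-2,7,10-trien-6-yl carbonate | OC/C=C(C)\CC[C@@H](OC(=O)OC(C)(C)C)/C(C)=C/CC=C(C)C | intermediate
11 | tert-butyl (2Z,6R,7E)-3,7,11-trimethyl-1-oxododeca-2,7,10-trien-6-yl carbonate | O=C/C=C(C)\CC[C@@H](OC(=O)OC(C)(C)C)/C(C)=C/CC=C(C)C | intermediate
12 | (3R,4S,5R,7R,8S,10R)-8-hydroxyeudesm-11-ene-3,4-diyl carbonate | O=C3O[C@@H]1CC[C@]2(C)C[C@H](O)[C@@H](C(C)=C)C[C@H]2[C@]1(C)O3 | intermediate
13 | (3R,4S,5R,7R,10R)-8-oxoeudesm-11-ene-3,4-diyl carbonate | O=C3O[C@@H]1CC[C@]2(C)CC(=O)[C@@H](C(C)=C)C[C@H]2[C@]1(C)O3 | intermediate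
14 | (3R,4S,5R,10R)-3,4-dihydroxyeudesm-7(11)-en-8-one | O[C@@H]1CC[C@]2(C)CC(=O)C(=C(C)C)C[C@H]2[C@]1(C)O | intermediate
15 | (3R,4S,5R,7S,10R)-7,11-epoxy-3,4-dihydroxyeudesman-8-one | O[C@@H]1CC[C@]2(C)CC(=O)[C@@](O3)(C3(C)C)C[C@H]2[C@]1(C)O | intermediate
16 | (3R,4S,5R,7S,10R)-3,4,7,11-tetrahydroxyeudesman-8-one | O[C@@H]1CC[C@]2(C)CC(=O)[C@@](O)(C(C)(C)O)C[C@H]2[C@]1(C)O | intermediate
17 | methyl angelate, methyl (2Z)-2-methylbut-2-enoate | C/C=C(C)\C(=O)OC | starting material
18 | angelyl alcohol, (2Z)-2-methylbut-2-en-1-ol | C/C=C(C)\CO | intermediate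
19 | [(2R,3S)-2,3-dimethyloxiran-2-yl]methanol | C[C@@H]1O[C@]1(C)CO | intermediate
20 | (2S,3S)-2,3-dimethyloxirane-2-carboxylic acid | C[C@@H]1O[C@]1(C)C(=O)O | intermediate
21 | (2S,3S)-2,3-dimethyloxirane-2-carboxylic 2,4,6-trichlorobenzoic anhydride | C[C@@H]1O[C@]1(C)C(=O)OC(=O)c1c(Cl)cc(Cl)cc1Cl | intermediate
22 | (3R,4S,5R,7S,10R)-4,7,11-trihydroxy-8-oxoeudesman-3-yl (2S,3S)-2,3-dimethyloxirane-2-carboxylate | C[C@@H]1O[C@]1(C)C(=O)O[C@@H]1CC[C@]2(C)CC(=O)[C@@](O)(C(C)(C)O)C[C@H]2[C@]1(C)O | target

**Step count and risks**

Total step count: 14. Longest linear sequence: 10 steps (steps 1, 3, 4, 5, 6, 7, 8, 9, 10, 14).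

Steps most likely to fail:

1. Step 7. The relay between the two ring closures may break down: the enolate left after the first closure may not be reprotonated in the flask, or the prenyl cation of the second closure may be trapped by fluoride or lose a proton towards C7. Material would then stall after ring A or spread over alkene isomers. Z-to-E isomerization of the enal before cyclization would in addition erode the trans ring fusion. Fallback (sets out from 11, returns at 12): the two closures are run as separate operations. Compound 11 is treated with Me2AlCl in CH2Cl2 at −78 °C, which should mediate only the conjugate addition with carbonate capture and hold the product as its aluminium enolate until aqueous quench, giving the monocyclic carbonate aldehyde F1. F1 is then cyclized with ZnBr2 in toluene at 0 °C, the standard citronellal-to-isopulegol carbonyl-ene conditions, to 12.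

2. Step 10. Under acid the epoxy ketone may rearrange (acyl shift to C11, or proton loss from a C11 methyl to an isopropenyl carbinol) faster than water adds at C11. Fallback (sets out from 13, returns at 16): the two hydroxyl groups are introduced separately, without an epoxide. The potassium dienolate of 13 (KHMDS, THF, −78 °C) is hydroxylated at C7 with the Davis oxaziridine from the axial α-face to give the 7α-hydroxy isopropenyl ketone carbonate F2. Mukaiyama hydration of the isopropenyl group (Mn(dpm)3, PhSiH3, O2, i-PrOH) should give the 7,11-diol carbonate F3. Brief carbonate methanolysis (K2CO3, MeOH, 0 °C) returns 16.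

3. Step 3. Alkenyl transfer to the unbranched aliphatic aldehyde may proceed with low facial selectivity, so that 8 is formed with insufficient enantiomeric purity. Fallback (sets out from 8 of low enantiomeric purity, returns at 8): the carbinol is oxidized with Dess–Martin periodinane to the α-methyl enone F4. The stereocentre is then set by Corey–Bakshi–Shibata reduction with the (S)-methyl oxazaborolidine and catecholborane, which should give the (R)-allylic alcohol 8 under reagent control.

Further compounds
F1 | step 7 | monocyclic carbonate aldehyde (7,8-seco-eudesm-7(11)-en-8-al 3α,4α-carbonate) | O=C3O[C@@H]1CC[C@](C)(CC=O)[C@@H](CC=C(C)C)[C@]1(C)O3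
F2 | step 10 | (3R,4S,5R,7S,10R)-7-hydroxy-8-oxoeudesm-11-ene-3,4-diyl carbonate | O=C3O[C@@H]1CC[C@]2(C)CC(=O)[C@@](O)(C(C)=C)C[C@H]2[C@]1(C)O3
F3 | step 10 | (3R,4S,5R,7S,10R)-7,11-dihydroxy-8-oxoeudesmane-3,4-diyl carbonate | O=C3O[C@@H]1CC[C@]2(C)CC(=O)[C@@](O)(C(C)(C)O)C[C@H]2[C@]1(C)O3
F4 | step 3 | (2Z,7E)-3,7,11-trimethyl-6-oxododeca-2,7,10-trien-1-yl acetate | CC(=O)OC/C=C(C)\CCC(=O)/C(C)=C/CC=C(C)C
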